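**Retrosynthetic overview**
1. Target 24 comes from acetylation of macrocyclic diol 23; the 14-membered ring is closed last by an intramolecular B-alkyl Suzuki coupling (C9–C10) of 21, which carries a vinyl epoxide and a (Z)-alkenyl iodide.
2. The vinyl epoxide comes from Sharpless epoxidation of the (Z)-allylic alcohol 10 (sets C12, C13), followed by a one-carbon extension at C11 (lactone → lactol → Wittig); the (Z)-alkenyl iodide comes from a Zhao–Wittig reaction on the masked C8 aldehyde.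
3. 10 comes from the unsaturated δ-lactone 9, made by a catalytic asymmetric vinylogous Mukaiyama aldol on enal 5 (sets C1, locks C12=C13 as Z).
4. 5 comes from SN2 allylation of (R)-6,7-epoxygeranyl acetate 2 (sets C6, gives the CMe2OH group); 2 comes from Shi epoxidation of geranyl acetate 1, which supplies the E-C2=C3 alkene.
5. Ring order: the oxirane is formed in step 7 and the 14-membered carbocycle in step 13; the δ-lactone and lactol rings are temporary.

Atom labels: C1 is the CHOAc carbon and C2 to C14 follow the ring in the order of the target SMILES (C6 bears the side chain, C12 and C13 are the oxirane carbons); C15 is the side-chain carbinol carbon.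
Assumption: in step 5 (R)-Tol-BINAP is taken as the ligand enantiomer that gives the (R)-carbinol; if the sense proves opposite, (S)-Tol-BINAP is used and nothing else changes.

**Step 1**
Reactants: 1 geranyl acetate [(2E)-3,7-dimethylocta-2,6-dien-1-yl acetate]
Product: 2 (2E)-5-[(2R)-3,3-dimethyloxiran-2-yl]-3-methylpent-2-en-1-yl acetate
Conditions: D-fructose-derived Shi ketone (0.3 equiv), 2KHSO5·KHSO4·K2SO4, K2CO3, Bu4NHSO4, MeCN/CH2(OMe)2/aq. Na2B4O7 buffer, 0 °C
Reagents that add atoms: potassium peroxymonosulfate KHSO5, [K+].[O-]S(=O)(=O)OO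
Why: Shi asymmetric epoxidation, in which the chiral dioxirane attacks only the electron-rich distal trisubstituted alkene (the 2,3-alkene is deactivated by the allylic acetate) through a spiro transition state that sets the oxirane CH centre as R.

**Step 2**
Reactants: 2 (2E)-5-[(2R)-3,3-dimethyloxiran-2-yl]-3-methylpent-2-en-1-yl acetate
Product: 4 (2E,6R)-6-(2-hydroxypropan-2-yl)-3-methylnona-2,8-dien-1-ol, via epoxy alkoxide 3 (not isolated)
Conditions: CH2=CHCH2MgCl (4.5 equiv), THF, 0 °C to rt; aq. NH4Cl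
Reagents that add atoms: allylmagnesium chloride, C=CC[Mg]Cl
Why: CH2=CHCH2MgCl first cleaves the acetate (giving 3) and then opens the trisubstituted epoxide by SN2 attack at its less hindered secondary carbon with inversion, which fixes C6 as R and unveils the tertiary carbinol.

**Step 3**
Reactants: 4 (2E,6R)-6-(2-hydroxypropan-2-yl)-3-methylnona-2,8-dien-1-ol
Product: 5 (2E,6R)-6-(2-hydroxypropan-2-yl)-3-methylnona-2,8-dienal
Conditions: MnO2 (activated, 15 equiv), CH2Cl2, rt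
Reagents that add atoms: none
Why: chemoselective allylic oxidation with MnO2 converts only the primary allylic alcohol into the E-enal and leaves the tertiary alcohol and the isolated alkene untouched.

**Step 4**
Reactants: 6 ethyl 3-methylbut-2-enoate
Product: 7 [(1-ethoxy-3-methylbuta-1,3-dien-1-yl)oxy]trimethylsilane
Conditions: LiN(i-Pr)2, THF, −78 °C; Me3SiCl, −78 °C to rt
Reagents that add atoms: chlorotrimethylsilane, C[Si](C)(C)Cl
Why: kinetic γ-deprotonation of the ester gives the extended dienolate (Li salt), which is trapped on oxygen as the silyl dienol ether (silyl ketene acetal formation).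

**Step 5**
Reactants: 5 (2E,6R)-6-(2-hydroxypropan-2-yl)-3-methylnona-2,8-dienal; 7 [(1-ethoxy-3-methylbuta-1,3-dien-1-yl)oxy]trimethylsilane
Product: 9 (6R)-6-[(1E,5R)-5-(2-hydroxypropan-2-yl)-2-methylocta-1,7-dien-1-yl]-4-methyl-5,6-dihydro-2H-pyran-2-one, via Z-aldolate 8 (not isolated)
Conditions: Cu(OTf)2 (10 mol%), (R)-Tol-BINAP (11 mol%), (Bu4N)[Ph3SiF2] (20 mol%), THF, −40 °C to rt; aq. HCl work-up
Reagents that add atoms: none
Why: catalytic asymmetric vinylogous Mukaiyama aldol reaction, in which the dienolate generated by the Cu(OTf)2/(R)-Tol-BINAP/(Bu4N)[Ph3SiF2] system adds through its γ-carbon to one face of the enal carbonyl and sets C1 as R, after which the (2Z)-aldolate 8 lactonises spontaneously and thereby locks the C12=C13 alkene as Z.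

**Step 6**
Reactants: 9 (6R)-6-[(1E,5R)-5-(2-hydroxypropan-2-yl)-2-methylocta-1,7-dien-1-yl]-4-methyl-5,6-dihydro-2H-pyran-2-one
Product: 10 (2Z,5R,6E,10R)-10-(2-hydroxypropan-2-yl)-3,7-dimethyltrideca-2,6,12-triene-1,5-diol
Conditions: i-Bu2AlH (5 equiv), CH2Cl2, −78 to 0 °C; aq. KNaC4H4O6
Reagents that add atoms: none
Why: 1,2-hydride reduction of the unsaturated lactone opens the ring to the diol, so the ring-imposed Z geometry is carried into a nerol-type primary allylic alcohol.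

**Step 7**
Reactants: 10 (2Z,5R,6E,10R)-10-(2-hydroxypropan-2-yl)-3,7-dimethyltrideca-2,6,12-triene-1,5-diol
Product: 11 (2R,3E,7R)-1-[(2R,3S)-3-(hydroxymethyl)-2-methyloxiran-2-yl]-7-(2-hydroxypropan-2-yl)-4-methyldeca-3,9-dien-2-ol
Conditions: Ti(OiPr)4 (20 mol%), L-(+)-diethyl tartrate (24 mol%), t-BuOOH, 4 Å molecular sieves, CH2Cl2, −20 °C
Reagents that add atoms: tert-butyl hydroperoxide, CC(C)(C)OO
Why: Sharpless asymmetric epoxidation, in which the Ti(OiPr)4/L-(+)-diethyl tartrate catalyst bound to the primary Z-allylic alcohol delivers oxygen to the face that gives the (12S,13R) cis-epoxide (the sense known for nerol), while the (R)-configured secondary allylic alcohol at C1 is the slow-reacting partner for this tartrate so its own alkene is left alone.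

**Step 8**
Reactants: 11 (2R,3E,7R)-1-[(2R,3S)-3-(hydroxymethyl)-2-methyloxiran-2-yl]-7-(2-hydroxypropan-2-yl)-4-methyldeca-3,9-dien-2-ol
Product: 14 (1R,4R,6R)-4-[(1E,5R)-5-(2-hydroxypropan-2-yl)-2-methylocta-1,7-dien-1-yl]-6-methyl-3,7-dioxabicyclo[4.1.0]heptan-2-one, via epoxy aldehyde 12 (not isolated), via lactol 13 (not isolated)
Conditions: TEMPO (20 mol%), PhI(OAc)2 (2.5 equiv), CH2Cl2, rt
Reagents that add atoms: none
Why: oxoammonium (TEMPO) oxidation takes the primary alcohol to aldehyde 12, which the C1 hydroxyl traps as the six-membered lactol 13 (possible because the epoxide is cis) and which is oxidised on to the δ-lactone, so the C1 oxygen and the C11 oxidation level are both masked for the next steps.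

**Step 9**
Reactants: 14 (1R,4R,6R)-4-[(1E,5R)-5-(2-hydroxypropan-2-yl)-2-methylocta-1,7-dien-1-yl]-6-methyl-3,7-dioxabicyclo[4.1.0]heptan-2-one
Product: 17 (1R,4R,6R)-4-[(1E)-4-[(3R)-5-hydroxy-2,2-dimethyloxolan-3-yl]-2-methylbut-1-en-1-yl]-6-methyl-3,7-dioxabicyclo[4.1.0]heptan-2-one, via diol 15 (not isolated), via hydroxy aldehyde 16 (not isolated)
Conditions: OsO4 (2 mol%), NaIO4 (4 equiv), 2,6-lutidine, 1,4-dioxane/H2O 3:1, rt
Reagents that add atoms: sodium periodate NaIO4, [Na+].[O-]I(=O)(=O)=O; osmium tetroxide OsO4 (catalytic oxygen carrier), O=[Os](=O)(=O)=O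
Why: Lemieux–Johnson cleavage, in which OsO4 dihydroxylates only the unhindered monosubstituted alkene (the trisubstituted alkene is deactivated by the allylic lactone oxygen), NaIO4 cleaves diol 15, and the tertiary alcohol captures aldehyde 16 as a five-membered lactol, the form in which the material is isolated.

**Step 10**
Reactants: 17 (1R,4R,6R)-4-[(1E)-4-[(3R)-5-hydroxy-2,2-dimethyloxolan-3-yl]-2-methylbut-1-en-1-yl]-6-methyl-3,7-dioxabicyclo[4.1.0]heptan-2-one
Product: 18 (1R,4R,6R)-4-[(1E,5R,7Z)-5-(2-hydroxypropan-2-yl)-8-iodo-2-methylnona-1,7-dien-1-yl]-6-methyl-3,7-dioxabicyclo[4.1.0]heptan-2-one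
Conditions: [Ph3PCH2CH3]I (3 equiv), n-BuLi, THF; I2, −78 °C; NaN(SiMe3)2, −20 °C; then 17, −78 to −20 °C
Reagents that add atoms: ethyltriphenylphosphonium iodide, CC[P+](c1ccccc1)(c1ccccc1)c1ccccc1.[I-]; iodine, II
Why: Zhao variant of the Wittig reaction carried out directly on the lactol, which is the closed tautomer of the γ-hydroxy aldehyde passed through in step 9 and reverts to that open form once the excess ylide deprotonates its hydroxyl, whereupon the non-stabilised α-iodoethylidene ylide gives the (Z)-2-iodo-2-alkene through the kinetically favoured cis-oxaphosphetane, so that iodine ends up cis to C7 and the tertiary hydroxyl is set free again.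

**Step 11**
Reactants: 18 (1R,4R,6R)-4-[(1E,5R,7Z)-5-(2-hydroxypropan-2-yl)-8-iodo-2-methylnona-1,7-dien-1-yl]-6-methyl-3,7-dioxabicyclo[4.1.0]heptan-2-one
Product: 19 (1R,4R,6R)-4-[(1E,5R,7Z)-5-(2-hydroxypropan-2-yl)-8-iodo-2-methylnona-1,7-dien-1-yl]-6-methyl-3,7-dioxabicyclo[4.1.0]heptan-2-ol
Conditions: i-Bu2AlH (2.2 equiv), CH2Cl2, −78 °C; MeOH, aq. KNaC4H4O6
Reagents that add atoms: none
Why: partial hydride reduction of the lactone at low temperature stops at the tetrahedral hemiacetal stage and gives the lactol without touching the epoxide or the alkenyl iodide.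

**Step 12**
Reactants: 19 (1R,4R,6R)-4-[(1E,5R,7Z)-5-(2-hydroxypropan-2-yl)-8-iodo-2-methylnona-1,7-dien-1-yl]-6-methyl-3,7-dioxabicyclo[4.1.0]heptan-2-ol
Product: 21 (2R,3E,7R,9Z)-1-[(2R,3S)-3-ethenyl-2-methyloxiran-2-yl]-7-(2-hydroxypropan-2-yl)-10-iodo-4-methylundeca-3,9-dien-2-ol, via epoxy aldehyde 20 (not isolated)
Conditions: [Ph3PCH3]Br (5 equiv), KN(SiMe3)2 (4.8 equiv), THF, 0 °C to rt
Reagents that add atoms: methyltriphenylphosphonium bromide, C[P+](c1ccccc1)(c1ccccc1)c1ccccc1.[Br-]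
Why: Wittig methylenation, in which the lactol opens to the α,β-epoxy aldehyde 20 that is olefinated to the vinyl epoxide, adding C10 and freeing the C1 hydroxyl in the same operation.

**Step 13**
Reactants: 21 (2R,3E,7R,9Z)-1-[(2R,3S)-3-ethenyl-2-methyloxiran-2-yl]-7-(2-hydroxypropan-2-yl)-10-iodo-4-methylundeca-3,9-dien-2-ol
Product: 23 (1R,3R,4E,8R,10Z,14S)-8-(2-hydroxypropan-2-yl)-1,5,11-trimethyl-15-oxabicyclo[12.1.0]pentadeca-4,10-dien-3-ol, via alkylborane 22 (not isolated)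
Conditions: 9-BBN (4 equiv), THF, 0 °C to rt; then slow addition to Pd(dppf)Cl2 (20 mol%), AsPh3 (40 mol%), Cs2CO3, DMF/THF/H2O, 2 mM, 50 °C
Reagents that add atoms: none
Why: anti-Markovnikov hydroboration of the only monosubstituted alkene gives the primary alkylborane 22, and intramolecular B-alkyl Suzuki–Miyaura coupling with the alkenyl iodide forms the C9–C10 bond with retention of the Z geometry, closing the 14-membered ring under high dilution.

**Step 14**
Reactants: 23 (1R,3R,4E,8R,10Z,14S)-8-(2-hydroxypropan-2-yl)-1,5,11-trimethyl-15-oxabicyclo[12.1.0]pentadeca-4,10-dien-3-ol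
Product: 24 [(1R,3R,4E,8R,10Z,14S)-8-(2-hydroxypropan-2-yl)-1,5,11-trimethyl-15-oxabicyclo[12.1.0]pentadeca-4,10-dien-3-yl] acetate
Conditions: Ac2O (1.5 equiv), pyridine, DMAP (5 mol%), CH2Cl2, 0 °C
Reagents that add atoms: acetic anhydride, CC(=O)OC(C)=O
Why: nucleophile-catalysed acylation esterifies the secondary allylic alcohol while the hindered tertiary alcohol does not react under these mild conditions, and no stereocentre is touched.

**Compound list**
1 | geranyl acetate [(2E)-3,7-dimethylocta-2,6-dien-1-yl acetate] | CC(=O)OC/C=C(\C)CCC=C(C)C | starting material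
2 | (2E)-5-[(2R)-3,3-dimethyloxiran-2-yl]-3-methylpent-2-en-1-yl acetate | CC(=O)OC/C=C(\C)CC[C@H]1OC1(C)C | intermediate
3 | (2E)-5-[(2R)-3,3-dimethyloxiran-2-yl]-3-methylpent-2-en-1-ol (held as its ClMg alkoxide) | OC/C=C(\C)CC[C@H]1OC1(C)C | intermediate
4 | (2E,6R)-6-(2-hydroxypropan-2-yl)-3-methylnona-2,8-dien-1-ol | OC/C=C(\C)CC[C@@H](C(C)(C)O)CC=C | intermediate
5 | (2E,6R)-6-(2-hydroxypropan-2-yl)-3-methylnona-2,8-dienal | O=C/C=C(\C)CC[C@@H](C(C)(C)O)CC=C | intermediate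
6 | ethyl 3-methylbut-2-enoate | CCOC(=O)C=C(C)C | starting material
7 | [(1-ethoxy-3-methylbuta-1,3-dien-1-yl)oxy]trimethylsilane | C=C(C)C=C(OCC)O[Si](C)(C)C | intermediate
8 | ethyl (2Z,5R,6E,10R)-5-hydroxy-10-(2-hydroxypropan-2-yl)-3,7-dimethyltrideca-2,6,12-trienoate (as the aldolate) | CCOC(=O)/C=C(/C)C[C@@H](O)/C=C(\C)CC[C@@H](C(C)(C)O)CC=C | intermediate
9 | (6R)-6-[(1E,5R)-5-(2-hydroxypropan-2-yl)-2-methylocta-1,7-dien-1-yl]-4-methyl-5,6-dihydro-2H-pyran-2-one | CC1=CC(=O)O[C@H](C1)/C=C(\C)CC[C@@H](C(C)(C)O)CC=C | intermediate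
10 | (2Z,5R,6E,10R)-10-(2-hydroxypropan-2-yl)-3,7-dimethyltrideca-2,6,12-triene-1,5-diol | OC/C=C(/C)C[C@@H](O)/C=C(\C)CC[C@@H](C(C)(C)O)CC=C | intermediate
11 | (2R,3E,7R)-1-[(2R,3S)-3-(hydroxymethyl)-2-methyloxiran-2-yl]-7-(2-hydroxypropan-2-yl)-4-methyldeca-3,9-dien-2-ol | OC[C@@H]1O[C@]1(C)C[C@@H](O)/C=C(\C)CC[C@@H](C(C)(C)O)CC=C | intermediate
12 | (2R,3R)-3-[(2R,3E,7R)-2-hydroxy-7-(2-hydroxypropan-2-yl)-4-methyldeca-3,9-dien-1-yl]-3-methyloxirane-2-carbaldehyde | O=C[C@@H]1O[C@]1(C)C[C@@H](O)/C=C(\C)CC[C@@H](C(C)(C)O)CC=C | intermediate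
13 | (1R,4R,6R)-4-[(1E,5R)-5-(2-hydroxypropan-2-yl)-2-methylocta-1,7-dien-1-yl]-6-methyl-3,7-dioxabicyclo[4.1.0]heptan-2-ol (both anomers) | OC1O[C@H](C[C@@]2(C)O[C@@H]12)/C=C(\C)CC[C@@H](C(C)(C)O)CC=C | intermediate
14 | (1R,4R,6R)-4-[(1E,5R)-5-(2-hydroxypropan-2-yl)-2-methylocta-1,7-dien-1-yl]-6-methyl-3,7-dioxabicyclo[4.1.0]heptan-2-one | O=C1O[C@H](C[C@@]2(C)O[C@@H]12)/C=C(\C)CC[C@@H](C(C)(C)O)CC=C | intermediate
15 | (1R,4R,6R)-4-[(1E,5R)-7,8-dihydroxy-5-(2-hydroxypropan-2-yl)-2-methyloct-1-en-1-yl]-6-methyl-3,7-dioxabicyclo[4.1.0]heptan-2-one | O=C1O[C@H](C[C@@]2(C)O[C@@H]12)/C=C(\C)CC[C@@H](C(C)(C)O)CC(O)CO | intermediate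
16 | (3R,6E)-3-(2-hydroxypropan-2-yl)-6-methyl-7-[(1R,4R,6R)-6-methyl-2-oxo-3,7-dioxabicyclo[4.1.0]heptan-4-yl]hept-6-enal | O=C1O[C@H](C[C@@]2(C)O[C@@H]12)/C=C(\C)CC[C@@H](C(C)(C)O)CC=O | intermediate
17 | (1R,4R,6R)-4-[(1E)-4-[(3R)-5-hydroxy-2,2-dimethyloxolan-3-yl]-2-methylbut-1-en-1-yl]-6-methyl-3,7-dioxabicyclo[4.1.0]heptan-2-one (both anomers) | O=C1O[C@H](C[C@@]2(C)O[C@@H]12)/C=C(\C)CC[C@@H]1CC(O)OC1(C)C | intermediate
18 | (1R,4R,6R)-4-[(1E,5R,7Z)-5-(2-hydroxypropan-2-yl)-8-iodo-2-methylnona-1,7-dien-1-yl]-6-methyl-3,7-dioxabicyclo[4.1.0]heptan-2-one | O=C1O[C@H](C[C@@]2(C)O[C@@H]12)/C=C(\C)CC[C@@H](C(C)(C)O)C/C=C(/C)I | intermediate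
19 | (1R,4R,6R)-4-[(1E,5R,7Z)-5-(2-hydroxypropan-2-yl)-8-iodo-2-methylnona-1,7-dien-1-yl]-6-methyl-3,7-dioxabicyclo[4.1.0]heptan-2-ol (both anomers) | OC1O[C@H](C[C@@]2(C)O[C@@H]12)/C=C(\C)CC[C@@H](C(C)(C)O)C/C=C(/C)I | intermediate
20 | (2R,3R)-3-[(2R,3E,7R,9Z)-2-hydroxy-7-(2-hydroxypropan-2-yl)-10-iodo-4-methylundeca-3,9-dien-1-yl]-3-methyloxirane-2-carbaldehyde | O=C[C@@H]1O[C@]1(C)C[C@@H](O)/C=C(\C)CC[C@@H](C(C)(C)O)C/C=C(/C)I | intermediate
21 | (2R,3E,7R,9Z)-1-[(2R,3S)-3-ethenyl-2-methyloxiran-2-yl]-7-(2-hydroxypropan-2-yl)-10-iodo-4-methylundeca-3,9-dien-2-ol | C=C[C@@H]1O[C@]1(C)C[C@@H](O)/C=C(\C)CC[C@@H](C(C)(C)O)C/C=C(/C)I | intermediate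
22 | (2R,3E,7R,9Z)-1-[(2R,3S)-3-[2-(9-borabicyclo[3.3.1]nonan-9-yl)ethyl]-2-methyloxiran-2-yl]-7-(2-hydroxypropan-2-yl)-10-iodo-4-methylundeca-3,9-dien-2-ol | B1(CC[C@@H]2O[C@]2(C)C[C@@H](O)/C=C(\C)CC[C@@H](C(C)(C)O)C/C=C(/C)I)C3CCCC1CCC3 | intermediate
23 | (1R,3R,4E,8R,10Z,14S)-8-(2-hydroxypropan-2-yl)-1,5,11-trimethyl-15-oxabicyclo[12.1.0]pentadeca-4,10-dien-3-ol | O[C@H]1/C=C(\C)CC[C@@H](C(C)(C)O)C/C=C(/C)CC[C@@H]2O[C@]2(C)C1 | intermediate
24 | [(1R,3R,4E,8R,10Z,14S)-8-(2-hydroxypropan-2-yl)-1,5,11-trimethyl-15-oxabicyclo[12.1.0]pentadeca-4,10-dien-3-yl] acetate | CC(=O)O[C@H]1/C=C(\C)CC[C@@H](C(C)(C)O)C/C=C(/C)CC[C@@H]2O[C@]2(C)C1 | target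

**Step count and risks**
Total step count: 14. Longest linear sequence: 13 steps (steps 1 to 3 and 5 to 14, from geranyl acetate 1).

The three steps most likely to fail:

Step 5 (asymmetric vinylogous aldol with lactonisation). The enal is β,β-disubstituted, the enantioselectivity may be only moderate, and the sense of induction is assumed. Any (1S) material becomes a separable diastereomer after step 7. The fallback sets out from 5 and comes back at 9. Enal 5 is allylated with the 2-methylallylborane made from (+)-B-methoxydiisopinocampheylborane and CH2=C(CH3)CH2MgCl (Et2O, −78 °C, then NaOH/H2O2); this Brown reagent is the enantiomer that gives R carbinols from aryl and alkenyl aldehydes, and it yields (4R,5E,9R)-9-(2-hydroxypropan-2-yl)-2,6-dimethyldodeca-1,5,11-trien-4-ol F1. The secondary hydroxyl is esterified with acryloyl chloride and i-Pr2NEt (CH2Cl2, 0 °C) to give (4R,5E,9R)-9-(2-hydroxypropan-2-yl)-2,6-dimethyldodeca-1,5,11-trien-4-yl prop-2-enoate F2. Ring-closing metathesis between the acrylate and the 1,1-disubstituted alkene (second-generation Grubbs catalyst RuCl2(=CHPh)(PCy3)(H2IMes), CH2Cl2, 2 mM, 40 °C, dilute so that six-ring closure outruns reaction at the remote allyl group) returns lactone 9.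

Step 10 (Zhao–Wittig). These iodo-ylide olefinations give modest yields, and here the ylide must also open a lactol next to an epoxy lactone. The fallback sets out from 17 and comes back at 18. Lactol 17 is treated with CBr4/PPh3/Et3N (CH2Cl2, 0 °C, Corey–Fuchs-type dibromo-olefination of its open aldehyde form) to give (1R,4R,6R)-4-[(1E,5R)-8,8-dibromo-5-(2-hydroxypropan-2-yl)-2-methylocta-1,7-dien-1-yl]-6-methyl-3,7-dioxabicyclo[4.1.0]heptan-2-one F3. A Pd(DPEphos)Cl2-catalysed Negishi coupling with MeZnCl (THF, 0 °C) replaces selectively the bromine trans to the chain and gives (1R,4R,6R)-4-[(1E,5R,7Z)-8-bromo-5-(2-hydroxypropan-2-yl)-2-methylnona-1,7-dien-1-yl]-6-methyl-3,7-dioxabicyclo[4.1.0]heptan-2-one F4, with bromine cis to C7. Halogen exchange with retention (CuI, NaI, N,N′-dimethylethane-1,2-diamine, 1,4-dioxane, 100 °C) then gives 18.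

Step 13 (hydroboration and macrocyclic B-alkyl Suzuki coupling). The borane sits γ to the epoxide oxygen and the ring closure competes with oligomerisation. The fallback sets out from 21 and comes back at 23. Compound 21 is hydroborated with 9-BBN and oxidised with NaBO3·4H2O to (2R,3E,7R,9Z)-1-[(2R,3S)-3-(2-hydroxyethyl)-2-methyloxiran-2-yl]-7-(2-hydroxypropan-2-yl)-10-iodo-4-methylundeca-3,9-dien-2-ol F5. The primary hydroxyl is converted with I2/PPh3/imidazole (CH2Cl2, 0 °C) into (2R,3E,7R,9Z)-7-(2-hydroxypropan-2-yl)-10-iodo-1-[(2R,3S)-3-(2-iodoethyl)-2-methyloxiran-2-yl]-4-methylundeca-3,9-dien-2-ol F6. The ring is then closed by reductive alkenyl–alkyl cross-electrophile coupling (NiCl2(dme), 4,4′-di-tert-butyl-2,2′-bipyridine, Mn powder, DMA, slow addition, 2 mM), which again gives 23 with the Z alkene retained.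

**Further compounds**
F1 | step 5 | (4R,5E,9R)-9-(2-hydroxypropan-2-yl)-2,6-dimethyldodeca-1,5,11-trien-4-ol | C=C(C)C[C@@H](O)/C=C(\C)CC[C@@H](C(C)(C)O)CC=C
F2 | step 5 | (4R,5E,9R)-9-(2-hydroxypropan-2-yl)-2,6-dimethyldodeca-1,5,11-trien-4-yl prop-2-enoate | C=CC(=O)O[C@H](CC(C)=C)/C=C(\C)CC[C@@H](C(C)(C)O)CC=C
F3 | step 10 | (1R,4R,6R)-4-[(1E,5R)-8,8-dibromo-5-(2-hydroxypropan-2-yl)-2-methylocta-1,7-dien-1-yl]-6-methyl-3,7-dioxabicyclo[4.1.0]heptan-2-one | O=C1O[C@H](C[C@@]2(C)O[C@@H]12)/C=C(\C)CC[C@@H](C(C)(C)O)CC=C(Br)Br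
F4 | step 10 | (1R,4R,6R)-4-[(1E,5R,7Z)-8-bromo-5-(2-hydroxypropan-2-yl)-2-methylnona-1,7-dien-1-yl]-6-methyl-3,7-dioxabicyclo[4.1.0]heptan-2-one | O=C1O[C@H](C[C@@]2(C)O[C@@H]12)/C=C(\C)CC[C@@H](C(C)(C)O)C/C=C(/C)Br
F5 | step 13 | (2R,3E,7R,9Z)-1-[(2R,3S)-3-(2-hydroxyethyl)-2-methyloxiran-2-yl]-7-(2-hydroxypropan-2-yl)-10-iodo-4-methylundeca-3,9-dien-2-ol | OCC[C@@H]1O[C@]1(C)C[C@@H](O)/C=C(\C)CC[C@@H](C(C)(C)O)C/C=C(/C)I
F6 | step 13 | (2R,3E,7R,9Z)-7-(2-hydroxypropan-2-yl)-10-iodo-1-[(2R,3S)-3-(2-iodoethyl)-2-methyloxiran-2-yl]-4-methylundeca-3,9-dien-2-ol | ICC[C@@H]1O[C@]1(C)C[C@@H](O)/C=C(\C)CC[C@@H](C(C)(C)O)C/C=C(/C)I
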